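**Retrosynthetic overview**
- Target ⇒ remove the ω-silyl group and the C-17 hydroxyl (late allylic hydroxylation) ⇒ ent-labda-7,13E-dien-15-yl 30-silyloxytriacontanoate ⇒ ester disconnection into ent-labda-7,13E-dien-15-ol and 30-silyloxytriacontanoic acid.
- ent-Labdadienol ⇒ ethyl ent-labda-7,13E-dien-15-oate ⇒ open C4–C5 and C9–C10 together ⇒ acyclic ethyl (2E,6E,10E)-geranylgeranoate ⇒ farnesylacetone + phosphonoacetate.
- Ring order: ring A, then ring B, in one enantioselective proton-initiated cascade that stops at the conjugated ester; C-5, C-9 and C-10 are all set there, and no ring is made before or after.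
- C30 acid ⇒ C11 + C8 + C11 by two Cu-catalysed sp3–sp3 Grignard couplings.
- The C-17 oxygen is installed after esterification, because the allylic ester deactivates the side-chain olefin and leaves the ring olefin as the reactive site.

Assumption: the acyl chain is read as 29 carbons beyond the carbonyl (30-hydroxytriacontanoyl), the ring stereocentres as the ent-labdane series (5R,9S,10R), and geometrically pure (5E,9E)-farnesylacetone is the commercial grade used.

**Route**

Step 1
Reactants: 1 (5E,9E)-farnesylacetone; 2 triethyl phosphonoacetate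
Product: 4 ethyl (2E,6E,10E)-geranylgeranoate, via sodium phosphonoacetate carbanion 3 (not isolated)
Conditions: NaH (1.3 equiv), THF, 0 °C; then 1, 0 → 50 °C, 16 h; SiO2 chromatography removes the 2Z isomer
Reagents that add atoms: none
Why: Horner–Wadsworth–Emmons olefination of the methyl ketone gives mainly the 2E enoate (about 4:1, thermodynamic control over the oxaphosphetane) and leaves the 6E and 10E olefins unchanged; no stereocentre is formed.

Step 2
Reactants: 4 ethyl (2E,6E,10E)-geranylgeranoate
Product: 6 ethyl ent-labda-7,13E-dien-15-oate (5R,9R,10R), via C-8 labdanyl cation 5 (not isolated)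
Conditions: confined chiral BINOL-derived imidodiphosphorimidate (IDPi) Brønsted acid (5 mol %; the antipode that gives the ent series, i.e. (+)-ambrox from homofarnesol), (CF3)3COH/CH2Cl2 1:1, −40 °C, 72 h; AgNO3–SiO2 chromatography
Reagents that add atoms: none
Why: Proposed new method: the chiral ion pair protonates the terminal olefin on one enantioface while 4 is folded chair–chair, the two E olefins then add anti in sequence (C4–C5, then C9–C10) so that the trans ring fusion and the equatorial C-9 side chain follow from the E geometries and the absolute sense of C-5, C-9 and C-10 from the catalyst antipode, and cation 5 cannot be captured by the conjugated, acid-bound 13,14-olefin, so it loses axial H-7 to the catalyst anion to give the endocyclic trisubstituted olefin (the usual main E1 product of this cation); this is a proton-initiated cation–olefin polyene bicyclisation whose closest known relatives are the chiral Brønsted acid (IDPi or BINOL·SnCl4) cyclisations of homofarnesol-type polyenes and the superacid cyclisation of polyprenoate esters that halts at the conjugated olefin.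

Step 3
Reactants: 6 ethyl ent-labda-7,13E-dien-15-oate
Product: 8 ent-labda-7,13E-dien-15-ol, via enal 7 (not isolated)
Conditions: DIBAL-H (2.5 equiv), CH2Cl2, −78 → 0 °C; aq. Rochelle salt
Reagents that add atoms: none
Why: DIBAL-H reduces the conjugated ester by two 1,2-hydride additions via the enal to the E-allylic alcohol and leaves the trisubstituted ring olefin and the three stereocentres untouched.

Step 4
Reactants: 9 11-bromoundecan-1-ol
Product: 10 (11-bromoundecyloxy)(tert-butyl)dimethylsilane
Conditions: TBSCl, imidazole, DMF, rt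
Reagents that add atoms: tert-butyldimethylsilyl chloride CC(C)(C)[Si](C)(C)Cl
Why: Standard silylation (imidazole-activated TBSCl) masks the hydroxyl so that a Grignard reagent can be made from the bromide.

Step 5
Reactants: 10 (11-bromoundecyloxy)(tert-butyl)dimethylsilane; 11 1,8-dibromooctane (4 equiv)
Product: 13 (19-bromononadecyloxy)(tert-butyl)dimethylsilane, via C11 Grignard reagent 12 (not isolated)
Conditions: Mg, THF, 45 °C; then added slowly to 11, Li2CuCl4 (3 mol %), THF, −10 °C → rt; excess 11 distilled off
Reagents that add atoms: none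
Why: Kochi–Tamura-type Cu-catalysed sp3–sp3 cross-coupling of a primary alkyl Grignard reagent with a primary bromide is fast at −10 °C, the silyl ether is inert, and the fourfold excess of dibromide keeps double coupling low.

Step 6
Reactants: 13 (19-bromononadecyloxy)(tert-butyl)dimethylsilane; 14 11-bromoundecanoic acid
Product: 17 30-[(tert-butyldimethylsilyl)oxy]triacontanoic acid, via C19 Grignard reagent 15 (not isolated), via chloromagnesium 11-bromoundecanoate 16 (not isolated)
Conditions: 13, Mg, THF, 50 °C; separately 14, t-BuMgCl (1.0 equiv), THF, −20 °C; combine, Li2CuCl4 (3 mol %), THF/NMP, −20 °C → rt; aq. NH4Cl, then citric acid to pH 4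
Reagents that add atoms: none
Why: The same Cu-catalysed Grignard–alkyl bromide coupling tolerates the carboxyl group once it is masked as its magnesium salt, so the C19 and C11 pieces join to the C30 acid with the acid function free for the next step.

Step 7
Reactants: 8 ent-labda-7,13E-dien-15-ol; 17 30-[(tert-butyldimethylsilyl)oxy]triacontanoic acid
Product: 19 ent-labda-7,13E-dien-15-yl 30-[(tert-butyldimethylsilyl)oxy]triacontanoate, via Yamaguchi mixed anhydride 18 (not isolated)
Conditions: 17, 2,4,6-Cl3C6H2COCl, Et3N, THF, rt, 2 h; then 8, DMAP, toluene, 40 °C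
Reagents that add atoms: none
Why: Yamaguchi esterification: the hindered aroyl group of the mixed anhydride directs DMAP and then the primary allylic alcohol to the aliphatic carbonyl, under basic conditions that cannot ionise the allylic C–O bond or touch the olefins.

Step 8
Reactants: 19 ent-labda-7,13E-dien-15-yl 30-[(tert-butyldimethylsilyl)oxy]triacontanoate
Product: 20 ent-17-hydroxylabda-7,13E-dien-15-yl 30-[(tert-butyldimethylsilyl)oxy]triacontanoate
Conditions: SeO2 (0.3 equiv), t-BuOOH (3 equiv), salicylic acid (10 mol %), CH2Cl2, 0 °C → rt, stopped at about 70 % conversion; 19 recycled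
Reagents that add atoms: tert-butyl hydroperoxide CC(C)(C)OO (terminal oxygen source); selenium dioxide O=[Se]=O (catalytic oxygen carrier)
Why: Sharpless-type SeO2/t-BuOOH allylic hydroxylation (ene reaction, then [2,3]-sigmatropic shift): selenium adds to C-7 of the electron-rich ring olefin and takes a C-17 hydrogen because C-9–H is tertiary and shielded, whereas the 13,14-olefin is deactivated by its allylic ester oxygen as in geranyl acetate; no stereocentre is touched (C-9 becomes S only through the priority change).

Step 9
Reactants: 20 ent-17-hydroxylabda-7,13E-dien-15-yl 30-[(tert-butyldimethylsilyl)oxy]triacontanoate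
Product: 21 ent-17-hydroxylabda-7,13E-dien-15-yl 30-hydroxytriacontanoate (target)
Conditions: HF·pyridine, THF/pyridine, 0 °C → rt
Reagents that add atoms: none
Why: Fluoride-driven cleavage of the primary silyl ether (Si–F bond formation) is orthogonal to the ester, the allylic alcohol and both olefins, and gives the target.

**Compound list**

1 | (5E,9E)-6,10,14-trimethylpentadeca-5,9,13-trien-2-one (E,E-farnesylacetone) | CC(C)=CCC/C(C)=C/CC/C(C)=C/CCC(C)=O | starting material
2 | triethyl phosphonoacetate | CCOC(=O)CP(=O)(OCC)OCC | starting material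
3 | sodium salt of the phosphonoacetate carbanion (formed in the flask) | CCOC(=O)[CH-]P(=O)(OCC)OCC.[Na+] | intermediate
4 | ethyl (2E,6E,10E)-3,7,11,15-tetramethylhexadeca-2,6,10,14-tetraenoate | CC(C)=CCC/C(C)=C/CC/C(C)=C/CC/C(C)=C/C(=O)OCC | intermediate
5 | C-8 carbocation of ethyl ent-labd-13E-en-15-oate, (5R,9R,10S) (formed in the flask) | C/C(=C\C(=O)OCC)CC[C@@H]1[C+](C)CC[C@@H]2C(C)(C)CCC[C@@]12C | intermediate
6 | ethyl (2E)-3-methyl-5-[(1R,4aR,8aR)-2,5,5,8a-tetramethyl-1,4,4a,5,6,7,8,8a-octahydronaphthalen-1-yl]pent-2-enoate (ethyl ent-labda-7,13E-dien-15-oate) | C/C(=C\C(=O)OCC)CC[C@@H]1C(C)=CC[C@@H]2C(C)(C)CCC[C@@]12C | intermediate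
7 | ent-labda-7,13E-dien-15-al (formed in the flask) | C/C(=C\C=O)CC[C@@H]1C(C)=CC[C@@H]2C(C)(C)CCC[C@@]12C | intermediate
8 | ent-labda-7,13E-dien-15-ol, (5R,9R,10R) | C/C(=C\CO)CC[C@@H]1C(C)=CC[C@@H]2C(C)(C)CCC[C@@]12C | intermediate
9 | 11-bromoundecan-1-ol | OCCCCCCCCCCCBr | starting material
10 | (11-bromoundecyloxy)(tert-butyl)dimethylsilane | CC(C)(C)[Si](C)(C)OCCCCCCCCCCCBr | intermediate
11 | 1,8-dibromooctane | BrCCCCCCCCBr | starting material
12 | [11-(tert-butyldimethylsilyloxy)undecyl]magnesium bromide (formed in the flask) | CC(C)(C)[Si](C)(C)OCCCCCCCCCCC[Mg]Br | intermediate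
13 | (19-bromononadecyloxy)(tert-butyl)dimethylsilane | CC(C)(C)[Si](C)(C)OCCCCCCCCCCCCCCCCCCCBr | intermediate
14 | 11-bromoundecanoic acid | OC(=O)CCCCCCCCCCBr | starting material
15 | [19-(tert-butyldimethylsilyloxy)nonadecyl]magnesium bromide (formed in the flask) | CC(C)(C)[Si](C)(C)OCCCCCCCCCCCCCCCCCCC[Mg]Br | intermediate
16 | chloromagnesium 11-bromoundecanoate (formed in the flask) | BrCCCCCCCCCCC(=O)O[Mg]Cl | intermediate
17 | 30-[(tert-butyldimethylsilyl)oxy]triacontanoic acid | CC(C)(C)[Si](C)(C)OCCCCCCCCCCCCCCCCCCCCCCCCCCCCCC(=O)O | intermediate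
18 | 30-[(tert-butyldimethylsilyl)oxy]triacontanoic 2,4,6-trichlorobenzoic anhydride (formed in the flask) | CC(C)(C)[Si](C)(C)OCCCCCCCCCCCCCCCCCCCCCCCCCCCCCC(=O)OC(=O)c1c(Cl)cc(Cl)cc1Cl | intermediate
19 | ent-labda-7,13E-dien-15-yl 30-[(tert-butyldimethylsilyl)oxy]triacontanoate, (5R,9R,10R) | C/C(=C\COC(=O)CCCCCCCCCCCCCCCCCCCCCCCCCCCCCO[Si](C)(C)C(C)(C)C)CC[C@@H]1C(C)=CC[C@@H]2C(C)(C)CCC[C@@]12C | intermediate
20 | ent-17-hydroxylabda-7,13E-dien-15-yl 30-[(tert-butyldimethylsilyl)oxy]triacontanoate, (5R,9S,10R) | C/C(=C\COC(=O)CCCCCCCCCCCCCCCCCCCCCCCCCCCCCO[Si](C)(C)C(C)(C)C)CC[C@@H]1C(CO)=CC[C@@H]2C(C)(C)CCC[C@@]12C | intermediate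
21 | (2E)-5-[(1S,4aR,8aR)-2-(hydroxymethyl)-5,5,8a-trimethyl-1,4,4a,5,6,7,8,8a-octahydronaphthalen-1-yl]-3-methylpent-2-en-1-yl 30-hydroxytriacontanoate | C/C(=C\COC(=O)CCCCCCCCCCCCCCCCCCCCCCCCCCCCCO)CC[C@@H]1C(CO)=CC[C@@H]2C(C)(C)CCC[C@@]12C | target

**Step count**

Total steps: 9. Longest linear sequence: 6 (steps 1, 2, 3, 7, 8, 9; the acid branch 4, 5, 6, 7, 8, 9 is equally long).

**Steps most likely to fail**

Step 2 is the highest risk. It asks for enantiocontrol without an internal nucleophile, a stop after two rings, and the Δ7 olefin rather than the Δ8(17) or Δ8 isomers; the enantiomer ratio would be checked on alcohol 8. The fallback sets out from 4 and returns at 6, and replaces the proton by an iodonium ion delivered by a chiral Lewis base. N-Iodosuccinimide with a stoichiometric BINOL-derived phosphoramidite promoter (antipode for the ent series) in toluene at −40 °C closes both rings in one operation and gives ethyl (3R)-3-iodo-ent-labda-7,13E-dien-15-oate F1, with iodine equatorial. Bu3SnH and AIBN in benzene at 80 °C then remove the iodine and give 6.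

Step 8 is the second risk. The site selectivity between the two trisubstituted olefins rests on analogy, and over-oxidation to the C-17 enal can occur on a late ester; any enal can be returned to 20 with NaBH4/CeCl3. The fallback sets out from 6 and returns at 20, and moves the oxidation ahead of the reduction. SeO2/t-BuOOH on 6, whose side-chain olefin is conjugated and inert, gives ethyl ent-17-hydroxylabda-7,13E-dien-15-oate F2. DIBAL-H reduces this to ent-labda-7,13E-diene-15,17-diol F3. Mixed anhydride 18 (0.95 equiv, DMAP, −40 °C) then acylates F3 once at the unhindered 15-OH, the 17-OH being flanked by the substituted C-9, and gives 20.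

Step 6 is the third risk. A waxy C19 Grignard reagent must couple with a poorly soluble magnesium carboxylate, and Wurtz homocoupling competes. The fallback sets out from 13 and returns at 17, and makes the same C19–C11 bond by acetylide alkylation. The dilithio salt of commercial undec-10-ynoic acid (n-BuLi 2.1 equiv, THF/DMPU, −78 → 25 °C) is alkylated by 13 to give 30-[(tert-butyldimethylsilyl)oxy]triacont-10-ynoic acid F4. H2 over Pd/C in EtOAc then saturates the triple bond and gives 17.

**Further compounds**

F1 | step 2 | ethyl (3R)-3-iodo-ent-labda-7,13E-dien-15-oate | C/C(=C\C(=O)OCC)CC[C@@H]1C(C)=CC[C@@H]2C(C)(C)[C@H](I)CC[C@@]12C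
F2 | step 8 | ethyl ent-17-hydroxylabda-7,13E-dien-15-oate | C/C(=C\C(=O)OCC)CC[C@@H]1C(CO)=CC[C@@H]2C(C)(C)CCC[C@@]12C
F3 | step 8 | ent-labda-7,13E-diene-15,17-diol | C/C(=C\CO)CC[C@@H]1C(CO)=CC[C@@H]2C(C)(C)CCC[C@@]12C
F4 | step 6 | 30-[(tert-butyldimethylsilyl)oxy]triacont-10-ynoic acid | CC(C)(C)[Si](C)(C)OCCCCCCCCCCCCCCCCCCCC#CCCCCCCCCC(=O)O
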